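## Retrosynthetic overview
1. The C1–C10 oxirane goes in last, by peracid epoxidation directed by the free C2–OH. The angelate is placed on C8–OH just before that.
2. The ten-membered carbocycle is closed at C7–C8. The β-carbon (C7) of a 3-(bromomethyl)butenolide is made nucleophilic as an allylchromium (a lactone homoenolate) and attacks the C8 aldehyde. This sets C7 and C8 and unveils the α-methylene lactone.
3. The butenolide comes from ring-closing metathesis of the 2-(bromomethyl)acrylate of the C6 allylic alcohol. C6 is set by Cornforth-controlled vinylation of a cis-epoxy aldehyde.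
4. The cis C4–C5 oxirane and the Z geometry come from a temporary six-membered unsaturated δ-lactone (C2–O–C6). It is made by an asymmetric vinylketene/enal [4+2] reaction and epoxidised anti to its C2 side chain.
5. Ring order: δ-lactone (temporary) → C4–C5 oxirane → butenolide → carbocycle → C1–C10 oxirane.

Assumption: C1–C15 follow germacrane numbering (lactone O on C6, angelate on C8, OH on C2). In step 3 the ligand's sense of induction is to be established on the first run.

## Route

Step 1
Reactants: 1 4-(tert-butyldimethylsilyloxy)but-1-yne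
Product: 4 (E)-5-(tert-butyldimethylsilyloxy)-3-methylpent-2-en-1-ol, via alkenyldimethylalane 2 (not isolated), via lithium alanate 3 (not isolated)
Conditions: AlMe3 (2.5 equiv), Cp2ZrCl2 (0.2 equiv), CH2Cl2, 0 °C → rt; n-BuLi, THF/hexane, −78 → 0 °C; (CH2O)n, rt; aq. K/Na tartrate
Reagents that add atoms: trimethylaluminium C[Al](C)C; formaldehyde (as paraformaldehyde) C=O
Why: Negishi zirconium-catalysed carboalumination adds methyl and aluminium syn across the terminal alkyne (Al on the terminus), which fixes the E C1=C10 geometry, and the derived alanate is hydroxymethylated with retention.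

Step 2
Reactants: 4 (E)-5-(tert-butyldimethylsilyloxy)-3-methylpent-2-en-1-ol
Product: 5 (E)-5-(tert-butyldimethylsilyloxy)-3-methylpent-2-enal
Conditions: MnO2 (15 equiv), CH2Cl2, rt
Reagents that add atoms: none
Why: Neutral, allylic-selective MnO2 oxidation gives the enal without E/Z scrambling and leaves the silyl ether alone.

Step 3
Reactants: 5 (E)-5-(tert-butyldimethylsilyloxy)-3-methylpent-2-enal; 6 3-methylbut-2-enoyl chloride
Product: 8 (6S)-6-[(E)-4-(tert-butyldimethylsilyloxy)-2-methylbut-1-enyl]-4-methyl-5,6-dihydro-2H-pyran-2-one, via isopropenylketene 7 (not isolated)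
Conditions: Er(OTf)3 (10 mol %), erythro-2-(pyrrolidin-1-yl)-1-phenylpropan-1-ol (20 mol %, enantiomer selected for the S-lactone), i-Pr2NEt (2.5 equiv), 6 added over 6 h, CH2Cl2, −10 °C
Reagents that add atoms: none
Why: In this cooperative Lewis acid/Lewis base vinylketene hetero-Diels–Alder reaction the base dehydrochlorinates 6 to 7, the ligand amine turns 7 into an s-cis ammonium dienolate and the Er-bound enal is attacked on its Si face, so one [4+2] event forms C2–C3, sets C2 (S) and locks C4=C5 as Z in the ring (non-enolisable conjugated aldehydes are the known substrates and this β,β-disubstituted enal extends that scope).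

Step 4
Reactants: 8 (6S)-6-[(E)-4-(tert-butyldimethylsilyloxy)-2-methylbut-1-enyl]-4-methyl-5,6-dihydro-2H-pyran-2-one
Product: 9 (1R,4S,6R)-4-[(E)-4-(tert-butyldimethylsilyloxy)-2-methylbut-1-enyl]-6-methyl-3,7-dioxabicyclo[4.1.0]heptan-2-one
Conditions: t-BuOOH (3 equiv, decane), benzyltrimethylammonium hydroxide (0.15 equiv), THF, 0 °C
Reagents that add atoms: tert-butyl hydroperoxide CC(C)(C)OO
Why: In this Weitz–Scheffer nucleophilic epoxidation the peroxide anion adds only to the electron-poor ring alkene, axially and anti to the pseudo-equatorial C2 side chain, and then closes, which sets C4 and C5 as the cis-fused oxirane trans to the side chain, leaves C1=C10 untouched and, with peroxide kept in excess over base, suppresses eliminative lactone opening.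

Step 5
Reactants: 9 (1R,4S,6R)-4-[(E)-4-(tert-butyldimethylsilyloxy)-2-methylbut-1-enyl]-6-methyl-3,7-dioxabicyclo[4.1.0]heptan-2-one
Product: 11 (2R,3R)-3-[(2S,3E)-2,6-bis(tert-butyldimethylsilyloxy)-4-methylhex-3-enyl]-N-methoxy-N,3-dimethyloxirane-2-carboxamide, via chloromagnesium alkoxide 10 (not isolated)
Conditions: MeNH(OMe)·HCl (2 equiv), i-PrMgCl (4 equiv), THF, −20 °C; then TBSOTf (2.5 equiv), −20 → 0 °C
Reagents that add atoms: N,O-dimethylhydroxylamine hydrochloride CNOC.Cl; tert-butyldimethylsilyl triflate CC(C)(C)[Si](C)(C)OS(=O)(=O)C(F)(F)F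
Why: Weinreb aminolysis opens the glycidic lactone at the acyl carbon and the released C2 alkoxide is silylated in the same flask before it can relactonise, so no stereocentre is touched.

Step 6
Reactants: 11 (2R,3R)-3-[(2S,3E)-2,6-bis(tert-butyldimethylsilyloxy)-4-methylhex-3-enyl]-N-methoxy-N,3-dimethyloxirane-2-carboxamide
Product: 12 (2R,3R)-3-[(2S,3E)-2,6-bis(tert-butyldimethylsilyloxy)-4-methylhex-3-enyl]-3-methyloxirane-2-carbaldehyde
Conditions: i-Bu2AlH (1.2 equiv), THF, −78 °C; aq. K/Na tartrate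
Reagents that add atoms: none
Why: Weinreb amide reduction stops at the aldehyde because the chelated tetrahedral adduct survives until work-up, and the oxirane and silyl ethers are inert at −78 °C.

Step 7
Reactants: 12 (2R,3R)-3-[(2S,3E)-2,6-bis(tert-butyldimethylsilyloxy)-4-methylhex-3-enyl]-3-methyloxirane-2-carbaldehyde; 13 2-(bromomethyl)acrylic acid
Product: 16 (1S)-1-{(2S,3R)-3-[(2S,3E)-2,6-bis(tert-butyldimethylsilyloxy)-4-methylhex-3-enyl]-3-methyloxiran-2-yl}prop-2-enyl 2-(bromomethyl)acrylate, via acid chloride 14 (not isolated), via bromomagnesium alkoxide 15 (not isolated)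
Conditions: side flask: 13, (COCl)2, DMF (cat.), CH2Cl2, 0 °C → rt, evaporate; main flask: 12, CH2=CHMgBr (1.1 equiv), THF, −78 °C, 1 h; then 14 in THF, −78 → 0 °C
Reagents that add atoms: vinylmagnesium bromide C=C[Mg]Br
Why: The Grignard addition follows Cornforth/Felkin–Anh control (C=O anti to the oxirane C–O bond, attack past H5 and away from the cis C3 branch) to give the 5,6-anti alkoxide (C6 S), which is acylated in situ by the amine-free acid chloride so that the allylic bromide is not quaternised.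

Step 8
Reactants: 16 (1S)-1-{(2S,3R)-3-[(2S,3E)-2,6-bis(tert-butyldimethylsilyloxy)-4-methylhex-3-enyl]-3-methyloxiran-2-yl}prop-2-enyl 2-(bromomethyl)acrylate
Product: 17 (5S)-3-(bromomethyl)-5-{(2S,3R)-3-[(2S,3E)-2,6-bis(tert-butyldimethylsilyloxy)-4-methylhex-3-enyl]-3-methyloxiran-2-yl}furan-2(5H)-one
Conditions: second-generation Grubbs catalyst (5 mol %), 1,4-benzoquinone (10 mol %), CH2Cl2 (5 mM), 40 °C
Reagents that add atoms: none
Why: Ring-closing metathesis starts at the only monosubstituted alkene and closes the favoured five-membered ring onto the 2-substituted acrylate (as methacrylates do), while the trisubstituted C1=C10 alkene, the oxirane, the bromide and C6 are spectators.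

Step 9
Reactants: 17 (5S)-3-(bromomethyl)-5-{(2S,3R)-3-[(2S,3E)-2,6-bis(tert-butyldimethylsilyloxy)-4-methylhex-3-enyl]-3-methyloxiran-2-yl}furan-2(5H)-one
Product: 18 (5S)-3-(bromomethyl)-5-{(2S,3R)-3-[(2S,3E)-2-(tert-butyldimethylsilyloxy)-6-hydroxy-4-methylhex-3-enyl]-3-methyloxiran-2-yl}furan-2(5H)-one
Conditions: Et3N·3HF (4 equiv), THF, 0 °C → rt, stopped when 17 is consumed
Reagents that add atoms: none
Why: In this sterically selective fluoride desilylation the unhindered primary silyl ether is cleaved well before the hindered secondary allylic one, and the nearly neutral reagent carries no free amine, so oxirane, butenolide and allylic bromide survive.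

Step 10
Reactants: 18 (5S)-3-(bromomethyl)-5-{(2S,3R)-3-[(2S,3E)-2-(tert-butyldimethylsilyloxy)-6-hydroxy-4-methylhex-3-enyl]-3-methyloxiran-2-yl}furan-2(5H)-one
Product: 19 (5S)-3-(bromomethyl)-5-{(2S,3R)-3-[(2S,3E)-2-(tert-butyldimethylsilyloxy)-4-methyl-6-oxohex-3-enyl]-3-methyloxiran-2-yl}furan-2(5H)-one
Conditions: Dess–Martin periodinane (1.3 equiv), NaHCO3 (5 equiv), CH2Cl2, 0 °C; used at once
Reagents that add atoms: none
Why: Buffered Dess–Martin oxidation gives the β,γ-unsaturated aldehyde without moving C1=C10 into conjugation.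

Step 11
Reactants: 19 (5S)-3-(bromomethyl)-5-{(2S,3R)-3-[(2S,3E)-2-(tert-butyldimethylsilyloxy)-4-methyl-6-oxohex-3-enyl]-3-methyloxiran-2-yl}furan-2(5H)-one
Product: 22 (1(10)E,2S,4R,5S,6S,7R,8S)-2-(tert-butyldimethylsilyloxy)-4,5-epoxy-8-hydroxygermacra-1(10),11(13)-dien-12,6-olide, via allylchromium dichloride 20 (not isolated), via chromium alkoxide 21 (not isolated)
Conditions: CrCl2 (8 equiv), THF (final 2 mM), 19 added by syringe pump over 12 h, rt; H2O
Reagents that add atoms: none
Why: Proposed new method: two CrCl2 reduce the allylic C–Br bond to an allyl trivalent-chromium species with the metal on C13, so the butenolide β-carbon C7 (normally a Michael acceptor site) becomes the nucleophilic γ-terminus and adds to the C8 aldehyde through a Zimmerman–Traxler chair, anti to the C5 branch on C6 (trans lactone, C7 R) and with C9 equatorial on the ring-enforced E-type allyl unit (7,8-anti, C8 S), while the alkene moves to C11=C13 and 1,4-elimination is shut off because the C6–O bond lies in the nodal plane of the allyl system; the closest known reactions are intermolecular Cr-, Zn- or In-mediated additions of 3-(bromomethyl)furan-2(5H)-one to aldehydes and Nozaki–Hiyama allylation macrocyclisations to ten-membered germacrane rings.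

Step 12
Reactants: 22 (1(10)E,2S,4R,5S,6S,7R,8S)-2-(tert-butyldimethylsilyloxy)-4,5-epoxy-8-hydroxygermacra-1(10),11(13)-dien-12,6-olide; 23 angelic acid [(Z)-2-methylbut-2-enoic acid]
Product: 25 (1(10)E,2S,4R,5S,6S,7R,8S)-8-angeloyloxy-2-(tert-butyldimethylsilyloxy)-4,5-epoxygermacra-1(10),11(13)-dien-12,6-olide, via mixed anhydride 24 (not isolated)
Conditions: 23, 2,4,6-trichlorobenzoyl chloride, Et3N, toluene, rt, 1 h; then 22, 75 °C
Reagents that add atoms: none
Why: Yamaguchi mixed-anhydride esterification run without a nucleophilic pyridine catalyst acylates the only free hydroxyl with retention at C8 and avoids the addition–elimination path that turns angelate into tiglate.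

Step 13
Reactants: 25 (1(10)E,2S,4R,5S,6S,7R,8S)-8-angeloyloxy-2-(tert-butyldimethylsilyloxy)-4,5-epoxygermacra-1(10),11(13)-dien-12,6-olide
Product: 26 (1(10)E,2S,4R,5S,6S,7R,8S)-8-angeloyloxy-4,5-epoxy-2-hydroxygermacra-1(10),11(13)-dien-12,6-olide
Conditions: HF·pyridine, pyridine, THF, 0 °C → rt
Reagents that add atoms: none
Why: Buffered fluoride desilylation frees the C2 alcohol without base (no Michael addition to the methylene lactone, no ester cleavage) and without enough acid to trigger transannular opening of the oxirane.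

Step 14
Reactants: 26 (1(10)E,2S,4R,5S,6S,7R,8S)-8-angeloyloxy-4,5-epoxy-2-hydroxygermacra-1(10),11(13)-dien-12,6-olide
Product: 27 target, (1R,2S,4R,5S,6S,7R,8S,10R)-8-angeloyloxy-1,10:4,5-diepoxy-2-hydroxygermacr-11(13)-en-12,6-olide
Conditions: m-CPBA (1.1 equiv), NaHCO3, CH2Cl2, 0 °C
Reagents that add atoms: m-chloroperbenzoic acid O=C(OO)c1cccc(Cl)c1
Why: In this Henbest hydroxyl-directed peracid epoxidation, A(1,3) strain with the cis C14 methyl places H2 in the alkene plane, so the C2–OH sits on the outer face of the ring alkene and delivers oxygen there (threo epoxy alcohol, C1 R and C10 R), while the electron-poor angelate and methylene lactone alkenes do not react.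

## Compound list
1 | 4-(tert-butyldimethylsilyloxy)but-1-yne | C#CCCO[Si](C)(C)C(C)(C)C | starting material
2 | dimethyl[(E)-4-(tert-butyldimethylsilyloxy)-2-methylbut-1-enyl]alane | C[Al](C)/C=C(\C)CCO[Si](C)(C)C(C)(C)C | intermediate
3 | lithium butyl[(E)-4-(tert-butyldimethylsilyloxy)-2-methylbut-1-enyl]dimethylalanate | [Li+].CCCC[Al-](C)(C)/C=C(\C)CCO[Si](C)(C)C(C)(C)C | intermediate
4 | (E)-5-(tert-butyldimethylsilyloxy)-3-methylpent-2-en-1-ol | OC/C=C(\C)CCO[Si](C)(C)C(C)(C)C | intermediate
5 | (E)-5-(tert-butyldimethylsilyloxy)-3-methylpent-2-enal | O=C/C=C(\C)CCO[Si](C)(C)C(C)(C)C | intermediate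
6 | 3-methylbut-2-enoyl chloride | CC(C)=CC(=O)Cl | starting material
7 | isopropenylketene (3-methylbuta-1,3-dien-1-one) | C=C(C)C=C=O | intermediate
8 | (6S)-unsaturated δ-lactone (C2 S, C4=C5 Z in the ring, C1=C10 E) | O=C1C=C(C)C[C@H](O1)/C=C(\C)CCO[Si](C)(C)C(C)(C)C | intermediate
9 | (1R,4S,6R)-epoxy δ-lactone, oxirane trans to the side chain | O=C1[C@@H]2O[C@]2(C)C[C@H](O1)/C=C(\C)CCO[Si](C)(C)C(C)(C)C | intermediate
10 | chloromagnesium C2 alkoxide of the ring-opened epoxy Weinreb amide | CON(C)C(=O)[C@@H]1O[C@]1(C)C[C@H](O[Mg]Cl)/C=C(\C)CCO[Si](C)(C)C(C)(C)C | intermediate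
11 | (2R,3R)-cis-epoxy Weinreb amide, C2 (S) and C8 as TBS ethers | CON(C)C(=O)[C@@H]1O[C@]1(C)C[C@H](O[Si](C)(C)C(C)(C)C)/C=C(\C)CCO[Si](C)(C)C(C)(C)C | intermediate
12 | (2R,3R)-cis-epoxy aldehyde (C6 aldehyde) | O=C[C@@H]1O[C@]1(C)C[C@H](O[Si](C)(C)C(C)(C)C)/C=C(\C)CCO[Si](C)(C)C(C)(C)C | intermediate
13 | 2-(bromomethyl)acrylic acid | C=C(CBr)C(=O)O | starting material
14 | 2-(bromomethyl)acryloyl chloride | C=C(CBr)C(=O)Cl | intermediate
15 | bromomagnesium alkoxide of the (6S)-allylic alcohol | C=C[C@H](O[Mg]Br)[C@@H]1O[C@]1(C)C[C@H](O[Si](C)(C)C(C)(C)C)/C=C(\C)CCO[Si](C)(C)C(C)(C)C | intermediate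
16 | (6S)-allylic 2-(bromomethyl)acrylate | C=C[C@H](OC(=O)C(=C)CBr)[C@@H]1O[C@]1(C)C[C@H](O[Si](C)(C)C(C)(C)C)/C=C(\C)CCO[Si](C)(C)C(C)(C)C | intermediate
17 | (5S)-3-(bromomethyl)butenolide, bis-TBS ether | BrCC1=C[C@H](OC1=O)[C@@H]2O[C@]2(C)C[C@H](O[Si](C)(C)C(C)(C)C)/C=C(\C)CCO[Si](C)(C)C(C)(C)C | intermediate
18 | (5S)-3-(bromomethyl)butenolide, free C8 primary alcohol | BrCC1=C[C@H](OC1=O)[C@@H]2O[C@]2(C)C[C@H](O[Si](C)(C)C(C)(C)C)/C=C(\C)CCO | intermediate
19 | (5S)-3-(bromomethyl)butenolide, C8 aldehyde | BrCC1=C[C@H](OC1=O)[C@@H]2O[C@]2(C)C[C@H](O[Si](C)(C)C(C)(C)C)/C=C(\C)CC=O | intermediate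
20 | allylchromium dichloride (Cr on C13) | Cl[Cr](Cl)CC1=C[C@H](OC1=O)[C@@H]2O[C@]2(C)C[C@H](O[Si](C)(C)C(C)(C)C)/C=C(\C)CC=O | intermediate
21 | C8 chromium alkoxide of the macrocycle | C=C1C(=O)O[C@H]2[C@H]1[C@@H](O[Cr](Cl)Cl)C/C(C)=C/[C@@H](O[Si](C)(C)C(C)(C)C)C[C@@]1(C)O[C@@H]21 | intermediate
22 | (2S,4R,5S,6S,7R,8S)-macrocyclic 8-alcohol, 2-OTBS, 1(10)E | C=C1C(=O)O[C@H]2[C@H]1[C@@H](O)C/C(C)=C/[C@@H](O[Si](C)(C)C(C)(C)C)C[C@@]1(C)O[C@@H]21 | intermediate
23 | angelic acid, (Z)-2-methylbut-2-enoic acid | C/C=C(/C)C(=O)O | starting material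
24 | angelic 2,4,6-trichlorobenzoic anhydride | C/C=C(/C)C(=O)OC(=O)c1c(Cl)cc(Cl)cc1Cl | intermediate
25 | 8-O-angelate, 2-OTBS | C=C1C(=O)O[C@H]2[C@H]1[C@@H](OC(=O)/C(C)=C\C)C/C(C)=C/[C@@H](O[Si](C)(C)C(C)(C)C)C[C@@]1(C)O[C@@H]21 | intermediate
26 | 8-O-angelate, free 2-OH | C=C1C(=O)O[C@H]2[C@H]1[C@@H](OC(=O)/C(C)=C\C)C/C(C)=C/[C@@H](O)C[C@@]1(C)O[C@@H]21 | intermediate
27 | CNP0388761.2 | C=C1C(=O)O[C@H]2[C@H]1[C@@H](OC(=O)/C(C)=C\C)C[C@@]1(C)O[C@@H]1[C@@H](O)C[C@@]1(C)O[C@@H]21 | target

## Step count and weak points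
Total step count: 14. The acid chloride 14 and the mixed anhydride 24 are made inside steps 7 and 12.
Longest linear sequence: 14 steps (1 → 27).

**Step 11 (macrocyclisation).** Divalent chromium could give simple reduction, dimers or attack through C13. The fallback keeps the same bond and the same nucleophilic C7 but uses a closed-shell nucleophile. It sets out from 19. Pd2(dba)3-catalysed borylation with B2pin2 (THF, high dilution, rt → 40 °C; zerovalent palladium inserts into the allylic C–Br bond) gives the 3-(pinacolborylmethyl)butenolide aldehyde F1. F1 closes thermally through a six-membered chair transition state to the macrocyclic C8 borate F2. Mild aqueous hydrolysis returns to the route at 22.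

**Step 3 (asymmetric [4+2]).** The β,β-disubstituted enal lies outside the proven aldehyde scope. The fallback sets out from 5. Brown methallylation with (−)-B-methallyldiisopinocampheylborane from (+)-α-pinene (Et2O, −78 °C; NaOH/H2O2) gives the (S)-homoallylic alcohol F3. Acryloyl chloride/Et3N gives the acrylate F4. Ring-closing metathesis with the second-generation Grubbs catalyst (CH2Cl2, 40 °C) closes C4=C5 as Z and returns at 8.

**Step 4 (nucleophilic epoxidation).** The β-methyl acceptor may react slowly, and base can open the lactone to a trienoate. The fallback replaces substrate control with reagent control and sets out from 8.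
- Aminolysis and silylation as in step 5 give the (Z)-enamide F5.
- i-Bu2AlH (−78 °C) gives the (Z)-enal F6.
- NaBH4/CeCl3 gives the (Z)-allylic alcohol F7.
- Sharpless epoxidation (Ti(OiPr)4, L-(+)-diethyl tartrate, t-BuOOH, 4 Å sieves, −20 °C; same sense as nerol → (2S,3R)-epoxide) gives the epoxy alcohol F8.
- Dess–Martin oxidation returns at 12.

## Further compounds
F1 | step 11 | 3-(pinacolborylmethyl)butenolide C8 aldehyde | CC1(C)OB(CC2=C[C@H](OC2=O)[C@@H]3O[C@]3(C)C[C@H](O[Si](C)(C)C(C)(C)C)/C=C(\C)CC=O)OC1(C)C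
F2 | step 11 | macrocyclic C8 pinacol borate | C=C1C(=O)O[C@H]2[C@H]1[C@@H](OB3OC(C)(C)C(C)(C)O3)C/C(C)=C/[C@@H](O[Si](C)(C)C(C)(C)C)C[C@@]1(C)O[C@@H]21
F3 | step 3 | (4S,5E)-8-(tert-butyldimethylsilyloxy)-2,6-dimethylocta-1,5-dien-4-ol | C=C(C)C[C@H](O)/C=C(\C)CCO[Si](C)(C)C(C)(C)C
F4 | step 3 | acrylate of F3 | C=C(C)C[C@H](OC(=O)C=C)/C=C(\C)CCO[Si](C)(C)C(C)(C)C
F5 | step 4 | (2Z,5S,6E)-5,9-bis(tert-butyldimethylsilyloxy)-N-methoxy-N,3,7-trimethylnona-2,6-dienamide | CON(C)C(=O)/C=C(C)\C[C@H](O[Si](C)(C)C(C)(C)C)/C=C(\C)CCO[Si](C)(C)C(C)(C)C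
F6 | step 4 | (2Z,5S,6E)-5,9-bis(tert-butyldimethylsilyloxy)-3,7-dimethylnona-2,6-dienal | O=C/C=C(C)\C[C@H](O[Si](C)(C)C(C)(C)C)/C=C(\C)CCO[Si](C)(C)C(C)(C)C
F7 | step 4 | (2Z,5S,6E)-5,9-bis(tert-butyldimethylsilyloxy)-3,7-dimethylnona-2,6-dien-1-ol | OC/C=C(C)\C[C@H](O[Si](C)(C)C(C)(C)C)/C=C(\C)CCO[Si](C)(C)C(C)(C)C
F8 | step 4 | {(2S,3R)-3-[(2S,3E)-2,6-bis(tert-butyldimethylsilyloxy)-4-methylhex-3-enyl]-3-methyloxiran-2-yl}methanol | OC[C@@H]1O[C@]1(C)C[C@H](O[Si](C)(C)C(C)(C)C)/C=C(\C)CCO[Si](C)(C)C(C)(C)C
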